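The C3=C4 alkene is traced back to a chroman and the anisyl-side carbonyl to a dimethyl ketal. Ring B is then cut at C4a–C5 and C6–C7, the ynone at its C(sp)–C(=O) bond, and the pyran ring at O1–C2 and C4–C4a.
Enabling feature: in ring B the acyl-bearing C6 lies between C5–OMe and C7–OH, and the C4a–C8a edge is shared with the pyran ring. C5–C6 therefore maps onto a β-methoxy ynone, and C7–C8–C8a–C4a onto a ketene silyl acetal conjugated with a cyclic enol ether.
Forward, the pyran ring comes first (γ-prenylation of acetoacetate, O-closure, silylation). In parallel the anisyl ketal Weinreb amide acylates methoxyacetylide.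
The [4+2] cycloaddition with aromatisation then builds ring B with all its substituents in place. Ketal hydrolysis frees the benzil, and DDQ introduces C3=C4 last.
Stereochemistry: the target has no stereocentre and its only alkene is ring-locked cis. The transient centres C4a and C7 of the cycloadduct disappear on aromatisation.
Key step: step 7

Assumption: the geometry of the ketene silyl acetal (drawn Z) is not controlled and does not matter, since that carbon becomes aromatic C7; the target is taken as the open, hydrogen-bonded benzil tautomer of the given SMILES.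

Step 1
Reactants: 1 methyl acetoacetate; 2 1-bromo-3-methylbut-2-ene (prenyl bromide)
Product: 4 methyl 7-methyl-3-oxooct-6-enoate, via acetoacetate dianion 3 (not isolated)
Conditions: NaH, THF, 0 °C; n-BuLi, 0 °C; then 2, 0 °C to rt; 1 M HCl quench
Reagents that add atoms: none
Why: γ-Alkylation of the acetoacetate dianion, in which the terminal carbanion of 3 is by far the more nucleophilic site and the allylic bromide reacts by SN2 at its primary carbon, forming the future C4–C4a bond.

Step 2
Reactants: 4 methyl 7-methyl-3-oxooct-6-enoate
Product: 5 methyl (E)-2-(6,6-dimethyltetrahydro-2H-pyran-2-ylidene)acetate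
Conditions: Amberlyst 15 (cat.), CH2Cl2, 0 °C to rt; resin filtered off at full conversion
Reagents that add atoms: none
Why: Acid-catalysed intramolecular Markovnikov hydroalkoxylation, in which protonation of the trisubstituted alkene places the charge on the CMe2 carbon, the ketone oxygen captures it faster than the enol carbon can, and loss of the doubly activated α-proton gives the conjugated E vinylogous carbonate, the resin being removed early so that slower C-alkylation cannot set in.

Step 3
Reactants: 5 methyl (E)-2-(6,6-dimethyltetrahydro-2H-pyran-2-ylidene)acetate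
Product: 7 (Z)-1-methoxy-1-(trimethylsilyloxy)-2-(6,6-dimethyl-5,6-dihydro-4H-pyran-2-yl)ethene, via lithium dienolate 6 (not isolated)
Conditions: LiN(i-Pr)2, THF, −78 °C; Me3SiCl, −78 °C to rt; pentane, filtration, bulb-to-bulb distillation
Reagents that add atoms: chlorotrimethylsilane, C[Si](C)(C)Cl
Why: Kinetic γ-deprotonation and O-silylation as in the preparation of Brassard-type dienes from 3-alkoxycrotonates, the ring CH2 cis to the ester being removed by the ester-bound amide base and the hard silyl chloride trapping dienolate 6 on oxygen.

Step 4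
Reactants: 8 methyl 2-(4-methoxyphenyl)-2-oxoacetate
Product: 9 methyl 2,2-dimethoxy-2-(4-methoxyphenyl)acetate
Conditions: HC(OMe)3, MeOH, H2SO4 (cat.), reflux
Reagents that add atoms: trimethyl orthoformate, COC(OC)OC; methanol, CO
Why: Acid-catalysed ketalisation driven by the orthoformate as water scavenger, the ester-activated ketone reacting through an oxocarbenium ion that the p-anisyl group stabilises while the methyl ester only exchanges with the solvent.

Step 5
Reactants: 9 methyl 2,2-dimethoxy-2-(4-methoxyphenyl)acetate
Product: 10 N,2,2-trimethoxy-2-(4-methoxyphenyl)-N-methylacetamide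
Conditions: MeNH(OMe)·HCl, i-PrMgCl, THF, −20 to 0 °C; cold 1 M HCl quench
Reagents that add atoms: N,O-dimethylhydroxylamine hydrochloride, CNOC.Cl
Why: Direct aminolysis of the ester by the chloromagnesium amide of N,O-dimethylhydroxylamine (Weinreb amide formation), helped by the two inductively activating α-methoxy groups and by the absence of any α-proton.

Step 6
Reactants: 11 2-chloro-1,1-dimethoxyethane; 10 N,2,2-trimethoxy-2-(4-methoxyphenyl)-N-methylacetamide
Product: 13 1,1,4-trimethoxy-1-(4-methoxyphenyl)but-3-yn-2-one, via lithium methoxyacetylide 12 (not isolated)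
Conditions: Et2NH, n-BuLi (3 equiv each per 11), THF, 0 °C; 11, 0 °C; then 10, −78 to −30 °C; inverse quench into cold 0.5 M HCl/Et2O
Reagents that add atoms: none
Why: Threefold base treatment of the chloroacetal (loss of MeOH, loss of HCl, deprotonation) is the standard in situ source of lithium alkoxyacetylides, and the Weinreb ketone synthesis holds at monoaddition until the cold acidic inverse quench, which protonates the amines before they can add to the ynone.

Step 7
Reactants: 7 (Z)-1-methoxy-1-(trimethylsilyloxy)-2-(6,6-dimethyl-5,6-dihydro-4H-pyran-2-yl)ethene; 13 1,1,4-trimethoxy-1-(4-methoxyphenyl)but-3-yn-2-one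
Product: 16 1-(7-hydroxy-5-methoxy-2,2-dimethylchroman-6-yl)-2,2-dimethoxy-2-(4-methoxyphenyl)ethan-1-one, via cyclohexadiene cycloadduct 14 (not isolated), via cross-conjugated dienone 15 (not isolated)
Conditions: 7 (2 equiv), PhMe, 100 °C, sealed tube, Ar; then SiO2, CH2Cl2/MeOH, rt
Reagents that add atoms: none
Why: Diene 7 carries three oxygen donors that all push electron density to the ring carbon C4a, whereas ynone 13 is electrophilic at its methoxy-bearing β-carbon C5, so a normal-electron-demand, strongly asynchronous Diels–Alder reaction forms C4a–C5 ahead of C6–C7 and gives cycloadduct 14. The closest known reaction type is the cycloaddition of Brassard-type 1-alkoxy-1-silyloxy-1,3-dienes to acetylenic ketones and esters with in situ aromatisation. Ring B closes as a six-membered carbocycle in an intermolecular [4+2] mode on the C4a–C8a edge of the pyran, and the s-cis diene conformer is accessible because the ring methylene C4 points outward at C4a. The mixed silyl ketal at C7 of 14 expels MeOSiMe3 to give dienone 15, whose C4a–H shifts to oxygen to give the C7 phenol, so the transient stereocentres C4a and C7 vanish and no stereocontrol is called for. The step needs regioselectivity (C4a to C5 and not to C6), secured by the matched polarisation of both partners and retained even if the reaction runs stepwise as vinylogous Michael addition and Claisen-type closure, and chemoselectivity for C≡C over C=O, secured by the quaternary ketal carbon shielding the ketone and by the absence of a Lewis acid, which also spares the ketal. Because a methyl ynol ether cannot lose an alkene by retro-ene fragmentation, the heating that the donor-deactivated alkyne requires is tolerable, and the second equivalent of 7 covers silyl transfer to the phenol as it forms.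

Step 8
Reactants: 16 1-(7-hydroxy-5-methoxy-2,2-dimethylchroman-6-yl)-2,2-dimethoxy-2-(4-methoxyphenyl)ethan-1-one
Product: 17 1-(7-hydroxy-5-methoxy-2,2-dimethylchroman-6-yl)-2-(4-methoxyphenyl)ethane-1,2-dione
Conditions: TFA, H2O, CH2Cl2, 0 °C to rt
Reagents that add atoms: water, O
Why: Acid-catalysed ketal hydrolysis, feasible next to a carbonyl group because the p-anisyl ring stabilises the oxocarbenium ion, and placed before the dehydrogenation so that the acid meets only the robust chroman and never the acid-sensitive 2H-chromene.

Step 9
Reactants: 17 1-(7-hydroxy-5-methoxy-2,2-dimethylchroman-6-yl)-2-(4-methoxyphenyl)ethane-1,2-dione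
Product: 18 1-(7-hydroxy-5-methoxy-2,2-dimethyl-2H-chromen-6-yl)-2-(4-methoxyphenyl)ethane-1,2-dione (CNP0170833.0)
Conditions: DDQ (1.3 equiv), 1,4-dioxane, reflux
Reagents that add atoms: none
Why: Classical DDQ dehydrogenation of a 2,2-dimethylchroman, in which hydride leaves benzylic C4 (cation stabilised by O1 and the C5 methoxy group ortho and by the C7 hydroxy group para to C4a), a C3 proton follows, and quaternary C2 blocks further oxidation.

Compound list
1 | methyl acetoacetate | COC(=O)CC(C)=O | starting material
2 | 1-bromo-3-methylbut-2-ene (prenyl bromide) | CC(C)=CCBr | starting material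
3 | sodium lithium dianion of methyl acetoacetate | [Na+].[Li+].C=C([O-])C=C([O-])OC | intermediate
4 | methyl 7-methyl-3-oxooct-6-enoate | COC(=O)CC(=O)CCC=C(C)C | intermediate
5 | methyl (E)-2-(6,6-dimethyltetrahydro-2H-pyran-2-ylidene)acetate | COC(=O)/C=C1/OC(C)(C)CCC1 | intermediate
6 | lithium dienolate of 5 (lithium 2-(6,6-dimethyl-5,6-dihydro-4H-pyran-2-yl)-1-methoxyethen-1-olate) | [Li+].CO/C([O-])=C/C1=CCCC(C)(C)O1 | intermediate
7 | (Z)-1-methoxy-1-(trimethylsilyloxy)-2-(6,6-dimethyl-5,6-dihydro-4H-pyran-2-yl)ethene | CO/C(O[Si](C)(C)C)=C/C1=CCCC(C)(C)O1 | intermediate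
8 | methyl 2-(4-methoxyphenyl)-2-oxoacetate | COC(=O)C(=O)c1ccc(OC)cc1 | starting material
9 | methyl 2,2-dimethoxy-2-(4-methoxyphenyl)acetate | COC(=O)C(OC)(OC)c1ccc(OC)cc1 | intermediate
10 | N,2,2-trimethoxy-2-(4-methoxyphenyl)-N-methylacetamide | CON(C)C(=O)C(OC)(OC)c1ccc(OC)cc1 | intermediate
11 | 2-chloro-1,1-dimethoxyethane | COC(CCl)OC | starting material
12 | lithium methoxyacetylide | [Li+].[C-]#COC | intermediate
13 | 1,1,4-trimethoxy-1-(4-methoxyphenyl)but-3-yn-2-one | COC#CC(=O)C(OC)(OC)c1ccc(OC)cc1 | intermediate
14 | 1-[5,7-dimethoxy-2,2-dimethyl-7-(trimethylsilyloxy)-3,4,4a,7-tetrahydro-2H-chromen-6-yl]-2,2-dimethoxy-2-(4-methoxyphenyl)ethan-1-one (racemic, configuration at C4a and C7 immaterial) | COC1=C(C(=O)C(OC)(OC)c2ccc(OC)cc2)C(OC)(O[Si](C)(C)C)C=C2OC(C)(C)CCC12 | intermediate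
15 | 6-[2,2-dimethoxy-2-(4-methoxyphenyl)acetyl]-5-methoxy-2,2-dimethyl-2,3,4,4a-tetrahydro-7H-chromen-7-one (racemic) | COC1=C(C(=O)C(OC)(OC)c2ccc(OC)cc2)C(=O)C=C2OC(C)(C)CCC12 | intermediate
16 | 1-(7-hydroxy-5-methoxy-2,2-dimethylchroman-6-yl)-2,2-dimethoxy-2-(4-methoxyphenyl)ethan-1-one | COc1ccc(C(OC)(OC)C(=O)c2c(O)cc3c(c2OC)CCC(C)(C)O3)cc1 | intermediate
17 | 1-(7-hydroxy-5-methoxy-2,2-dimethylchroman-6-yl)-2-(4-methoxyphenyl)ethane-1,2-dione | COc1ccc(C(=O)C(=O)c2c(O)cc3c(c2OC)CCC(C)(C)O3)cc1 | intermediate
18 | 1-(7-hydroxy-5-methoxy-2,2-dimethyl-2H-chromen-6-yl)-2-(4-methoxyphenyl)ethane-1,2-dione | COc1ccc(C(=O)C(=O)c2c(O)cc3c(c2OC)C=CC(C)(C)O3)cc1 | target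

Total step count: 9 (three steps for each arm, three after their union).
Longest linear sequence: 6 steps (steps 1, 2, 3, 7, 8, 9; the arm of steps 4, 5, 6 is equally long).

Steps most likely to fail

**Step 7.** The donor-substituted alkyne may cycloadd so slowly that protodesilylation or thermal decay of the diene, and oligomerisation of the ynone, win the race.
- The fallback sets out from 10 and 7 and returns at 16. It replaces the donor on the alkyne by a halogen placeholder.
- HC≡CMgBr and 10 should give 1,1-dimethoxy-1-(4-methoxyphenyl)but-3-yn-2-one F1.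
- NBS with catalytic AgNO3 in acetone should convert this into 4-bromo-1,1-dimethoxy-1-(4-methoxyphenyl)but-3-yn-2-one F2, an inductively activated dienophile of the 3-bromopropiolate kind.
- Cycloaddition of F2 with 7 under the same polarity control, with loss of MeOSiMe3, should give 1-(5-bromo-7-hydroxy-2,2-dimethylchroman-6-yl)-2,2-dimethoxy-2-(4-methoxyphenyl)ethan-1-one F3.
- Ullmann-type methoxylation (NaOMe, CuBr, DMF/MeOH, 110 °C), of the kind used on bromophenolic carbonyl compounds and helped here by the ortho ketone, then installs the C5 methoxy group and delivers 16.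

**Step 2.** Extended contact with acid may let the O-closure reverse and drain into C-alkylation at the carbon between the two carbonyl groups (carbocyclisation).
- The fallback sets out from 4 and returns at 5. It closes the ring with an electrophile other than a proton, under non-acidic conditions.
- PhSeCl and K2CO3 in CH2Cl2 at −78 °C should open the seleniranium ion at its tertiary carbon with the keto-ester oxygen. This is the kinetic six-membered Markovnikov closure known for alkenyl β-keto esters and o-prenylphenols.
- The product should be methyl (E)-2-[6,6-dimethyl-5-(phenylselanyl)tetrahydro-2H-pyran-2-ylidene]acetate F4.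
- Radical deselenation with n-Bu3SnH and AIBN in toluene at 80 °C then gives 5.

**Step 6.** Two failure modes are possible. Diethylamine or N,O-dimethylhydroxylamine may add in conjugate fashion at the moment the ketone is released. The acid may also hydrate the ynol ether during the quench.
- The fallback sets out from 10 and 11 and returns at 13. It makes the carbonyl group only after all amines are gone.
- i-Bu2AlH in THF at −78 °C should reduce 10 to 2,2-dimethoxy-2-(4-methoxyphenyl)acetaldehyde F5.
- Acetylide 12, generated from 11 as before, should add to F5 to give 1,1,4-trimethoxy-1-(4-methoxyphenyl)but-3-yn-2-ol F6. This alcohol is not an electrophile and tolerates a neutral aqueous work-up.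
- MnO2 in CH2Cl2 then oxidises the propargylic alcohol to 13 under neutral, amine-free conditions.

Further compounds
F1 | step 7 | 1,1-dimethoxy-1-(4-methoxyphenyl)but-3-yn-2-one | C#CC(=O)C(OC)(OC)c1ccc(OC)cc1
F2 | step 7 | 4-bromo-1,1-dimethoxy-1-(4-methoxyphenyl)but-3-yn-2-one | BrC#CC(=O)C(OC)(OC)c1ccc(OC)cc1
F3 | step 7 | 1-(5-bromo-7-hydroxy-2,2-dimethylchroman-6-yl)-2,2-dimethoxy-2-(4-methoxyphenyl)ethan-1-one | COc1ccc(C(OC)(OC)C(=O)c2c(O)cc3c(c2Br)CCC(C)(C)O3)cc1
F4 | step 2 | methyl (E)-2-[6,6-dimethyl-5-(phenylselanyl)tetrahydro-2H-pyran-2-ylidene]acetate (racemic) | COC(=O)/C=C1/OC(C)(C)C([Se]c2ccccc2)CC1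
F5 | step 6 | 2,2-dimethoxy-2-(4-methoxyphenyl)acetaldehyde | COc1ccc(C(OC)(OC)C=O)cc1
F6 | step 6 | 1,1,4-trimethoxy-1-(4-methoxyphenyl)but-3-yn-2-ol (racemic) | COC#CC(O)C(OC)(OC)c1ccc(OC)cc1
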